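**Retrosynthetic overview**

- The target is an all-cis oxane (O1, C2 aryl, C4 OH, C6 arylethyl). Without O1, the chain C2–C3–C4–C5–C6 is the carbon ring of a cyclopentanone whose carbonyl carbon is C2, and whose C4 oxygen and C6 side chain are the 1,3-cis pair of a 2-alkyl-4-oxycyclopentanone.
- C2 is disconnected last: the aryl group comes from an aryllithium added to a δ-lactone carbonyl, and the C2–H bond from hydride delivered to the resulting cyclic oxocarbenium ion.
- The δ-lactone is traced back, by removal of O1 from between C2 and C6 (Baeyer–Villiger), to the cis-2-(arylethyl)-4-silyloxycyclopentanone.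
- That ketone comes from hydrogenation of a 2-alkylcyclopentenone anti to the silyloxy group; the enone comes from B-alkyl Suzuki coupling of a 2-iodoenone with the 9-BBN adduct of silylated 4-vinylguaiacol. C4 is bought with (S)-4-silyloxycyclopentenone.
- Ring order: the carbocycle and both arenes are bought; the oxane ring is the only ring formed, in step 5, by ring expansion.

Key step: step 5

Assumption: (S)-4-(tert-butyldimethylsilyloxy)cyclopent-2-en-1-one is taken as a purchasable enantiopure building block.

Remark: both phenols are carried as triisopropylsilyl ethers, because aryl tert-butyldimethylsilyl ethers are cleaved by carbonate or phosphate bases in aqueous DMF, the medium of step 3. The secondary alcohol keeps the tert-butyldimethylsilyl group that comes with the enone.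

**Route**

Step 1
Reactants: 1 2-methoxy-4-vinylphenol
Product: 2 triisopropyl(2-methoxy-4-vinylphenoxy)silane
Conditions: TIPSCl, imidazole, DMF, 0 °C to rt
Reagents that add atoms: triisopropylsilyl chloride (TIPSCl), CC(C)[Si](Cl)(C(C)C)C(C)C
Why: O-silylation of a phenol (silyl ether formation with imidazole as base and nucleophilic catalyst) should be clean, and the bulky silyl group is expected to survive the aqueous base of step 3.

Step 2
Reactants: 3 (S)-4-(tert-butyldimethylsilyloxy)cyclopent-2-en-1-one
Product: 4 (S)-4-(tert-butyldimethylsilyloxy)-2-iodocyclopent-2-en-1-one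
Conditions: I2, pyridine, CH2Cl2, 0 °C to rt
Reagents that add atoms: iodine, II
Why: α-Iodination of an enone with I2/pyridine (conjugate addition of pyridine, iodination of the enolate, elimination of pyridine) is established for 4-silyloxycyclopentenones and does not touch the C4 stereocentre.

Step 3
Reactants: 2 triisopropyl(2-methoxy-4-vinylphenoxy)silane; 4 (S)-4-(tert-butyldimethylsilyloxy)-2-iodocyclopent-2-en-1-one
Product: 6 (S)-4-(tert-butyldimethylsilyloxy)-2-{2-[3-methoxy-4-(triisopropylsilyloxy)phenyl]ethyl}cyclopent-2-en-1-one, via B-alkyl-9-BBN adduct 5 (not isolated)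
Conditions: 2 (1.3 equiv), 9-BBN (1.25 equiv), THF, 0 °C to rt; then 3 M aq K3PO4, 4 (1.0 equiv), Pd(dppf)Cl2 (5 mol%), AsPh3 (10 mol%), DMF, rt
Reagents that add atoms: none
Why: Hydroboration of the styrene with 9-BBN places boron on the terminal carbon, and the room-temperature B-alkyl Suzuki–Miyaura coupling with a 2-iodoenone (zerovalent palladium formed from Pd(dppf)Cl2, AsPh3 as co-ligand) should form the C2–CH2 bond without β-hydride loss; the alkene is kept in slight excess over 9-BBN so that no B–H remains to reduce the enone.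

Step 4
Reactants: 6 (S)-4-(tert-butyldimethylsilyloxy)-2-{2-[3-methoxy-4-(triisopropylsilyloxy)phenyl]ethyl}cyclopent-2-en-1-one
Product: 7 (2S,4R)-4-(tert-butyldimethylsilyloxy)-2-{2-[3-methoxy-4-(triisopropylsilyloxy)phenyl]ethyl}cyclopentan-1-one
Conditions: H2 (1 atm), 10% Pd/C, EtOAc, rt
Reagents that add atoms: none
Why: Heterogeneous catalytic hydrogenation should add both hydrogens to the trisubstituted ring alkene from the face opposite the allylic C4 silyloxy group, so that the C2 side chain ends cis to the silyloxy group (C2 = S), while the neutral aprotic medium is expected to avoid hydrogenolysis at C4 and epimerisation at C2.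

Step 5
Reactants: 7 (2S,4R)-4-(tert-butyldimethylsilyloxy)-2-{2-[3-methoxy-4-(triisopropylsilyloxy)phenyl]ethyl}cyclopentan-1-one
Product: 8 (4R,6S)-4-(tert-butyldimethylsilyloxy)-6-{2-[3-methoxy-4-(triisopropylsilyloxy)phenyl]ethyl}tetrahydro-2H-pyran-2-one
Conditions: mCPBA (2.5 equiv), solid NaHCO3 (4 equiv), CH2Cl2, 0 °C to rt
Reagents that add atoms: m-chloroperbenzoic acid (mCPBA), O=C(OO)c1cccc(Cl)c1
Why: The peracid adds to the ketone carbonyl to give the Criegee tetrahedral adduct, and the ring bond C1–C2 that lies antiperiplanar to the O–O bond shifts from carbon to oxygen as 3-chlorobenzoate leaves (Baeyer–Villiger oxidation). The closest known reaction type is the peracid oxidation of 2-alkylcyclopentanones to 6-alkyl δ-lactones, the reaction that turns 2-pentylcyclopentanone into δ-decalactone. The six-membered ring arises by ring expansion of the five-membered carbocycle through insertion of one oxygen atom, not by a cyclisation, so no ring-closure geometry has to be met. No stereocentre is created: the migrating carbon keeps its configuration because the shift is concerted and suprafacial, so C2 (S) of 7 becomes C6 (S) of 8, and C4 is a spectator. The step needs migration of C2 in preference to C5, which the substrate secures twice: C2 is secondary and C5 primary, and C5 is the direct neighbour of the oxygen-bearing C4, whose inductive pull disfavours positive charge at C5 in the migration transition state. It also needs the β-silyloxy ketone and the β-silyloxy lactone to survive, which the solid NaHCO3 should ensure by keeping the medium free of strong acid without being basic enough to enolise the ketone toward C5.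

Step 6
Reactants: 9 4-bromo-2-methoxyphenol
Product: 10 (4-bromo-2-methoxyphenoxy)triisopropylsilane
Conditions: TIPSCl, imidazole, DMF, rt
Reagents that add atoms: triisopropylsilyl chloride (TIPSCl), CC(C)[Si](Cl)(C(C)C)C(C)C
Why: O-silylation of a phenol, as in step 1, should give an aryl bromide whose silyl ether is para to bromine and therefore cannot migrate to carbon after lithiation.

Step 7
Reactants: 10 (4-bromo-2-methoxyphenoxy)triisopropylsilane; 8 (4R,6S)-4-(tert-butyldimethylsilyloxy)-6-{2-[3-methoxy-4-(triisopropylsilyloxy)phenyl]ethyl}tetrahydro-2H-pyran-2-one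
Product: 12 (4R,6S)-4-(tert-butyldimethylsilyloxy)-2-[3-methoxy-4-(triisopropylsilyloxy)phenyl]-6-{2-[3-methoxy-4-(triisopropylsilyloxy)phenyl]ethyl}tetrahydro-2H-pyran-2-ol (anomeric mixture, in equilibrium with the open δ-hydroxy ketone), via aryllithium 11 (not isolated)
Conditions: 10 (1.3 equiv), n-BuLi (1.25 equiv), THF, −78 °C; then 8 (1.0 equiv) in THF, −78 °C; AcOH (1.5 equiv), −78 °C, then aqueous work-up
Reagents that add atoms: none
Why: Bromine–lithium exchange followed by 1,2-addition of the aryllithium to the δ-lactone carbonyl should stop at the lithium hemiketal alkoxide, which is stable at −78 °C and so blocks a second addition; the cold acetic acid quench avoids base-induced loss of the C4 silyloxy group, and the configuration at the new hemiketal carbon is irrelevant because step 8 erases it.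

Step 8
Reactants: 12 (4R,6S)-4-(tert-butyldimethylsilyloxy)-2-[3-methoxy-4-(triisopropylsilyloxy)phenyl]-6-{2-[3-methoxy-4-(triisopropylsilyloxy)phenyl]ethyl}tetrahydro-2H-pyran-2-ol
Product: 13 (2S,4R,6S)-4-(tert-butyldimethylsilyloxy)-2-[3-methoxy-4-(triisopropylsilyloxy)phenyl]-6-{2-[3-methoxy-4-(triisopropylsilyloxy)phenyl]ethyl}tetrahydro-2H-pyran
Conditions: Et3SiH (5 equiv), BF3·OEt2 (2 equiv), CH2Cl2/MeCN (1:1), −78 to −40 °C
Reagents that add atoms: none
Why: Reductive deoxygenation of a lactol (ionic hydrogenation): BF3 ionises the hemiketal to an aryl-stabilised cyclic oxocarbenium ion, whose half-chair holds the cis C4 silyloxy and C6 chain both pseudo-equatorial, and axial delivery of hydride from Et3SiH should place the aryl group equatorial, giving the 2,6-cis ether (C2 = S).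

Step 9
Reactants: 13 (2S,4R,6S)-4-(tert-butyldimethylsilyloxy)-2-[3-methoxy-4-(triisopropylsilyloxy)phenyl]-6-{2-[3-methoxy-4-(triisopropylsilyloxy)phenyl]ethyl}tetrahydro-2H-pyran
Product: 14 (2S,4R,6S)-2-(4-hydroxy-3-methoxyphenyl)-6-[2-(4-hydroxy-3-methoxyphenyl)ethyl]tetrahydro-2H-pyran-4-ol (target)
Conditions: Bu4NF (4 equiv), AcOH (4 equiv), THF, 0 °C to rt
Reagents that add atoms: none
Why: Fluoride-mediated cleavage of the three silyl ethers should free both phenols and the C4 alcohol, and the acetic acid buffer keeps the para-hydroxybenzylic ether from opening through a phenoxide-derived quinone methide, so that C2 is not epimerised.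

**Compound list**

1 | 2-methoxy-4-vinylphenol | COc1cc(C=C)ccc1O | starting material
2 | triisopropyl(2-methoxy-4-vinylphenoxy)silane | COc1cc(C=C)ccc1O[Si](C(C)C)(C(C)C)C(C)C | intermediate
3 | (S)-4-(tert-butyldimethylsilyloxy)cyclopent-2-en-1-one | O=C1C=C[C@@H](O[Si](C)(C)C(C)(C)C)C1 | starting material
4 | (S)-4-(tert-butyldimethylsilyloxy)-2-iodocyclopent-2-en-1-one | O=C1C(I)=C[C@@H](O[Si](C)(C)C(C)(C)C)C1 | intermediate
5 | 9-{2-[3-methoxy-4-(triisopropylsilyloxy)phenyl]ethyl}-9-borabicyclo[3.3.1]nonane | COc1cc(CCB2C3CCCC2CCC3)ccc1O[Si](C(C)C)(C(C)C)C(C)C | intermediate (not isolated)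
6 | (S)-4-(tert-butyldimethylsilyloxy)-2-{2-[3-methoxy-4-(triisopropylsilyloxy)phenyl]ethyl}cyclopent-2-en-1-one | COc1cc(CCC2=C[C@@H](O[Si](C)(C)C(C)(C)C)CC2=O)ccc1O[Si](C(C)C)(C(C)C)C(C)C | intermediate
7 | (2S,4R)-4-(tert-butyldimethylsilyloxy)-2-{2-[3-methoxy-4-(triisopropylsilyloxy)phenyl]ethyl}cyclopentan-1-one | COc1cc(CC[C@H]2C[C@@H](O[Si](C)(C)C(C)(C)C)CC2=O)ccc1O[Si](C(C)C)(C(C)C)C(C)C | intermediate (key-step precursor)
8 | (4R,6S)-4-(tert-butyldimethylsilyloxy)-6-{2-[3-methoxy-4-(triisopropylsilyloxy)phenyl]ethyl}tetrahydro-2H-pyran-2-one | COc1cc(CC[C@H]2C[C@@H](O[Si](C)(C)C(C)(C)C)CC(=O)O2)ccc1O[Si](C(C)C)(C(C)C)C(C)C | intermediate (key-step product)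
9 | 4-bromo-2-methoxyphenol | COc1cc(Br)ccc1O | starting material
10 | (4-bromo-2-methoxyphenoxy)triisopropylsilane | COc1cc(Br)ccc1O[Si](C(C)C)(C(C)C)C(C)C | intermediate
11 | [3-methoxy-4-(triisopropylsilyloxy)phenyl]lithium | COc1cc([Li])ccc1O[Si](C(C)C)(C(C)C)C(C)C | intermediate (not isolated)
12 | (4R,6S)-4-(tert-butyldimethylsilyloxy)-2-[3-methoxy-4-(triisopropylsilyloxy)phenyl]-6-{2-[3-methoxy-4-(triisopropylsilyloxy)phenyl]ethyl}tetrahydro-2H-pyran-2-ol, mixture at C2 | COc1cc(CC[C@H]2C[C@@H](O[Si](C)(C)C(C)(C)C)CC(O)(c3ccc(O[Si](C(C)C)(C(C)C)C(C)C)c(OC)c3)O2)ccc1O[Si](C(C)C)(C(C)C)C(C)C | intermediate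
13 | (2S,4R,6S)-4-(tert-butyldimethylsilyloxy)-2-[3-methoxy-4-(triisopropylsilyloxy)phenyl]-6-{2-[3-methoxy-4-(triisopropylsilyloxy)phenyl]ethyl}tetrahydro-2H-pyran | COc1cc(CC[C@H]2C[C@@H](O[Si](C)(C)C(C)(C)C)C[C@@H](c3ccc(O[Si](C(C)C)(C(C)C)C(C)C)c(OC)c3)O2)ccc1O[Si](C(C)C)(C(C)C)C(C)C | intermediate
14 | (2S,4R,6S)-2-(4-hydroxy-3-methoxyphenyl)-6-[2-(4-hydroxy-3-methoxyphenyl)ethyl]tetrahydro-2H-pyran-4-ol | COc1cc(CC[C@H]2C[C@@H](O)C[C@@H](c3ccc(O)c(OC)c3)O2)ccc1O | target

**Totals**

Total step count: 9.
Longest linear sequence: 7 steps (step 1 or 2, then steps 3, 4, 5, 7, 8, 9).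

**Steps most likely to fail**

1. Step 5 (Baeyer–Villiger). What may go wrong: peracid addition to the five-membered ketone is slow. Over the long reaction time, enolisation toward C5 with β-elimination of silanol, migration of the C5 methylene in place of C2, or oxidation of the electron-rich arene may compete. The fallback sets out from enone 6 and comes back at lactone 8; it replaces oxygen insertion by ring cleavage and re-closure and does not depend on step 4 either.
   - 1,4-Hydrosilylation of 6 with Et3SiH and RhCl(PPh3)3 (1 mol%, THF, 50 °C) should give the silyl enol ether (R)-4-(tert-butyldimethylsilyloxy)-2-{2-[3-methoxy-4-(triisopropylsilyloxy)phenyl]ethyl}-1-(triethylsilyloxy)cyclopent-1-ene F1, with the double bond fixed between the old C1 and C2.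
   - Ozonolysis (O3, CH2Cl2, −78 °C, stopped at an indicator end point; then PPh3 and aqueous work-up) should cleave that bond to the keto acid (R)-3-(tert-butyldimethylsilyloxy)-7-[3-methoxy-4-(triisopropylsilyloxy)phenyl]-5-oxoheptanoic acid F2.
   - HF·pyridine (THF, 0 °C) should remove the secondary silyl ether faster than the aryl one and give the β-hydroxy ketone (R)-3-hydroxy-7-[3-methoxy-4-(triisopropylsilyloxy)phenyl]-5-oxoheptanoic acid F3.
   - Evans–Saksena reduction with Me4NBH(OAc)3 (MeCN/AcOH, −30 °C) delivers hydride intramolecularly from the C3 alkoxyborohydride and should give the 1,3-anti diol (3R,5S)-3,5-dihydroxy-7-[3-methoxy-4-(triisopropylsilyloxy)phenyl]heptanoic acid F4.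
   - Acid-catalysed lactonisation (PPTS, CH2Cl2) should close F4 to the cis hydroxy lactone (4R,6S)-4-hydroxy-6-{2-[3-methoxy-4-(triisopropylsilyloxy)phenyl]ethyl}tetrahydro-2H-pyran-2-one F5.
   - Silylation (TBSCl, imidazole, DMF) should return lactone 8.

2. Step 7 (aryllithium addition). What may go wrong: the aryllithium acts as a base at C3 of the lactone and triggers β-elimination of the C4 silyloxy group, or the tetrahedral adduct collapses in the flask and takes up a second aryl group. The fallback sets out from lactone 8 and comes back at lactol 12.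
   - Weinreb aminolysis (MeNH(OMe)·HCl, AlMe3, CH2Cl2, 0 °C to rt) should open the lactone to the hydroxy amide (3R,5S)-3-(tert-butyldimethylsilyloxy)-5-hydroxy-N-methoxy-7-[3-methoxy-4-(triisopropylsilyloxy)phenyl]-N-methylheptanamide F6.
   - F6 is treated with 2.3 equiv of aryllithium 11 (THF, −78 to −40 °C; the first equivalent deprotonates the alcohol). The five-membered lithium chelate of the Weinreb adduct should persist until the acetic acid quench, which releases the δ-hydroxy aryl ketone, and this closes to lactol 12.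

3. Step 8 (lactol reduction). What may go wrong: proton loss from the oxocarbenium ion gives the cyclic enol ether, whose C4 silyloxy group is then allylic and can ionise under the Lewis acid. The electron-rich benzylic C–O bond of the product may also ionise and be reduced with ring opening, silyl ethers may be lost, or the 2,6-cis selectivity may erode. The fallback sets out from lactol 12 and comes back at 13, and uses no Lewis acid.
   - Dehydration (MsCl, Et3N, CH2Cl2, 0 °C) should give the cyclic enol ether (2S,4R)-4-(tert-butyldimethylsilyloxy)-6-[3-methoxy-4-(triisopropylsilyloxy)phenyl]-2-{2-[3-methoxy-4-(triisopropylsilyloxy)phenyl]ethyl}-3,4-dihydro-2H-pyran F7.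
   - Hydrogenation of F7 (H2, 10% Pd/C, EtOAc with a trace of Et3N, rt) should add hydrogen from the face opposite the C2 chain and the allylic C4 silyloxy group, which places the aryl group cis to both and gives 13.

**Further compounds**

F1 | step 5 | (R)-4-(tert-butyldimethylsilyloxy)-2-{2-[3-methoxy-4-(triisopropylsilyloxy)phenyl]ethyl}-1-(triethylsilyloxy)cyclopent-1-ene | COc1cc(CCC2=C(O[Si](CC)(CC)CC)C[C@H](O[Si](C)(C)C(C)(C)C)C2)ccc1O[Si](C(C)C)(C(C)C)C(C)C
F2 | step 5 | (R)-3-(tert-butyldimethylsilyloxy)-7-[3-methoxy-4-(triisopropylsilyloxy)phenyl]-5-oxoheptanoic acid | COc1cc(CCC(=O)C[C@@H](O[Si](C)(C)C(C)(C)C)CC(=O)O)ccc1O[Si](C(C)C)(C(C)C)C(C)C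
F3 | step 5 | (R)-3-hydroxy-7-[3-methoxy-4-(triisopropylsilyloxy)phenyl]-5-oxoheptanoic acid | COc1cc(CCC(=O)C[C@@H](O)CC(=O)O)ccc1O[Si](C(C)C)(C(C)C)C(C)C
F4 | step 5 | (3R,5S)-3,5-dihydroxy-7-[3-methoxy-4-(triisopropylsilyloxy)phenyl]heptanoic acid | COc1cc(CC[C@H](O)C[C@@H](O)CC(=O)O)ccc1O[Si](C(C)C)(C(C)C)C(C)C
F5 | step 5 | (4R,6S)-4-hydroxy-6-{2-[3-methoxy-4-(triisopropylsilyloxy)phenyl]ethyl}tetrahydro-2H-pyran-2-one | COc1cc(CC[C@H]2C[C@@H](O)CC(=O)O2)ccc1O[Si](C(C)C)(C(C)C)C(C)C
F6 | step 7 | (3R,5S)-3-(tert-butyldimethylsilyloxy)-5-hydroxy-N-methoxy-7-[3-methoxy-4-(triisopropylsilyloxy)phenyl]-N-methylheptanamide | COc1cc(CC[C@H](O)C[C@@H](O[Si](C)(C)C(C)(C)C)CC(=O)N(C)OC)ccc1O[Si](C(C)C)(C(C)C)C(C)C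
F7 | step 8 | (2S,4R)-4-(tert-butyldimethylsilyloxy)-6-[3-methoxy-4-(triisopropylsilyloxy)phenyl]-2-{2-[3-methoxy-4-(triisopropylsilyloxy)phenyl]ethyl}-3,4-dihydro-2H-pyran | COc1cc(CC[C@H]2C[C@@H](O[Si](C)(C)C(C)(C)C)C=C(c3ccc(O[Si](C(C)C)(C(C)C)C(C)C)c(OC)c3)O2)ccc1O[Si](C(C)C)(C(C)C)C(C)C
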